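**Plan**
- Retrosynthesis: (a) cut the bond between the internal alkene carbon and the cyclobutane CH, giving a terminal alkyne and a cyclobutanecarboxylic acid with CO2 as a traceless handle; (b) cut the ester C–O bond (linoleic acid + pent-4-yn-1-ol); (c) re-close the keto acid to a 2-acetylcyclopentanone and remove the acetyl group; (d) cut the two cyclobutane bonds ([2+2] of cyclopentenone and isobutene).
- Enabling feature: the alkene is 1,1-disubstituted with its internal carbon on the ring CH, which is the Markovnikov hydroalkylation pattern of a terminal alkyne. That ring CH is secondary and flanked by the stereocentre carrying the 3-oxobutyl chain. The sequence ring CH–ring CH–CH2–CH2–C(=O)CH3 is the opened form of a 2-acetylcyclopentanone fused to the 3,3-dimethylcyclobutane, whose ring carbonyl becomes the carboxyl group.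
- Forward: the cyclobutane arises first by photocycloaddition onto cyclopentenone; the cyclopentanone is a temporary ring that is acetylated and then opened; the alkyne ester is made separately and the two fragments are joined last.
- Stereochemistry: the chain-bearing ring carbon (R) comes from the chiral Lewis acid in the [2+2]; the alkenyl-bearing carbon (S) is set in the joining step, trans to it, through a planar radical; both Z-alkenes come from linoleic acid.

Key step: step 5

Assumption: the target is the trans-(1S,2R) cyclobutane as written (the natural caryophyllane configuration). The hand of the oxazaborolidine in step 1 that delivers (1R,5R)-3 is to be assigned in the first run, and any shortfall in enantiomeric purity of 3 is to be removed by preparative chromatography on a chiral phase before step 2.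

Step 1
Reactants: 1 cyclopent-2-en-1-one; 2 2-methylpropene (isobutene)
Product: 3 (1R,5R)-6,6-dimethylbicyclo[3.2.0]heptan-2-one
Conditions: AlBr3 adduct of 1-(2,4,6-trifluorophenyl)-3,3-bis(3,5-dimethylphenyl)tetrahydro-1H,3H-pyrrolo[1,2-c][1,3,2]oxazaborole (one enantiomer, 50 mol %), 2 (excess), CH2Cl2, −75 °C, hν (366 nm)
Reagents that add atoms: none
Why: Chiral-Lewis-acid-catalysed enone–olefin [2+2] photocycloaddition, in which the AlBr3-activated oxazaborolidine binds the enone carbonyl, shifts its absorption so that mainly the complex is excited and shields one face, so the β-carbon stereocentre (C5, later the chain-bearing ring carbon) is catalyst-controlled, the head-to-tail orientation (CMe2 on the β-carbon) is the usual one for a 1,1-dialkyl alkene, and the four/five ring fusion can only be cis.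

Step 2
Reactants: 3 (1R,5R)-6,6-dimethylbicyclo[3.2.0]heptan-2-one
Product: 5 (1R,5R)-3-acetyl-6,6-dimethylbicyclo[3.2.0]heptan-2-one, via morpholine enamine 4 (not isolated)
Conditions: morpholine, TsOH·H2O (cat.), PhMe, reflux, Dean–Stark; then AcCl, Et3N, CH2Cl2, 0 °C → rt; then aq. HCl, rt
Reagents that add atoms: acetyl chloride, CC(=O)Cl
Why: Stork enamine acylation, in which the enamine forms toward the CH2 side (a double bond toward the ring-fusion carbon would be exocyclic to the cyclobutane), is C-acetylated and is hydrolysed to the 2-acylcyclopentanone, with no fixed new stereocentre because the acetyl-bearing carbon is enolised.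

Step 3
Reactants: 5 (1R,5R)-3-acetyl-6,6-dimethylbicyclo[3.2.0]heptan-2-one
Product: 6 (1R,2R)-3,3-dimethyl-2-(3-oxobutyl)cyclobutane-1-carboxylic acid
Conditions: KOH (3 equiv), H2O/EtOH, 60 °C; then aq. HCl to pH 2
Reagents that add atoms: potassium hydroxide, [K+].[OH-]
Why: Retro-Claisen cleavage of a 2-acylcyclopentanone, in which hydroxide adds to the strained ring carbonyl and the ring C–C bond breaks to expel the methyl-ketone enolate, so the ring carbonyl becomes the carboxyl group on the cyclobutane and the acetyl-bearing carbon becomes the CH2 next to the ketone, while the chain-bearing stereocentre is untouched and the configuration at the carboxyl-bearing carbon (drawn cis, as formed with retention) is of no consequence.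

Step 4
Reactants: 7 linoleic acid, (9Z,12Z)-octadeca-9,12-dienoic acid; 8 pent-4-yn-1-ol
Product: 9 pent-4-yn-1-yl (9Z,12Z)-octadeca-9,12-dienoate
Conditions: DIC, DMAP (cat.), CH2Cl2, 0 °C → rt
Reagents that add atoms: none
Why: Steglich esterification under neutral conditions, which leaves the skipped Z,Z-diene and the terminal alkyne untouched.

Step 5
Reactants: 6 (1R,2R)-3,3-dimethyl-2-(3-oxobutyl)cyclobutane-1-carboxylic acid; 9 pent-4-yn-1-yl (9Z,12Z)-octadeca-9,12-dienoate
Product: 11 4-[(1S,2R)-3,3-dimethyl-2-(3-oxobutyl)cyclobutyl]pent-4-en-1-yl (9Z,12Z)-octadeca-9,12-dienoate (IN0146), via cyclobutyl radical 10 (not isolated)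
Conditions: [Ir{dF(CF3)ppy}2(dtbbpy)]PF6 (1 mol %; dF(CF3)ppy = 3,5-difluoro-2-[5-(trifluoromethyl)pyridin-2-yl]phenyl, dtbbpy = 4,4'-di-tert-butyl-2,2'-bipyridine), NiCl2·glyme (10 mol %), dtbbpy (10 mol %), 1,1,3,3-tetramethylguanidine (20 mol %), 9 (1.5 equiv), DMSO/MeCN, blue LEDs (450 nm), rt, degassed
Reagents that add atoms: none
Why: Metallaphotoredox decarboxylative hydroalkylation: the excited iridium photocatalyst oxidises the carboxylate of 6, loss of CO2 gives the secondary cyclobutyl radical 10, low-valent nickel–bipyridine captures it, the alkyl–nickel bond adds syn across the alkyne of 9 with the ring carbon going to the internal alkyne carbon, and protonolysis of the alkenyl–nickel bond by the carboxylic acid releases the 1,1-disubstituted alkene while the reduced photocatalyst returns the electron to nickel. The closest known reaction type is the photoredox/nickel Markovnikov hydroalkylation of terminal alkynes with aliphatic carboxylic acids, here applied to a cyclobutanecarboxylic acid. No ring is closed, and the four-membered ring passes through unchanged because ring opening of a cyclobutyl radical is slow. The new stereocentre (the ring carbon receiving the alkenyl group) is controlled by the neighbouring one: radical 10 is planar, nickel takes it up on the face anti to the adjacent 3-oxobutyl chain and the C–C bond forms with retention at that carbon, so both epimers of 6 should converge on the trans-(1S,2R) ring. The step needs Markovnikov regioselectivity (nickel prefers the unhindered alkyne terminus), trans selectivity (adjacent chain), and chemoselectivity for the alkyne over the two Z-alkenes, the bis-allylic C–H bonds, the ester and the ketone, which rests on the much faster insertion of a terminal alkyne and on the absence of hydrogen-abstracting oxygen radicals.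

**Compound list**
1 | cyclopent-2-en-1-one | O=C1C=CCC1 | starting material
2 | 2-methylpropene (isobutene) | C=C(C)C | starting material
3 | (1R,5R)-6,6-dimethylbicyclo[3.2.0]heptan-2-one | O=C1CC[C@@H]2[C@H]1CC2(C)C | intermediate
4 | 4-[(1R,5R)-6,6-dimethylbicyclo[3.2.0]hept-2-en-2-yl]morpholine | C1(N3CCOCC3)=CC[C@@H]2[C@H]1CC2(C)C | intermediate
5 | (1R,5R)-3-acetyl-6,6-dimethylbicyclo[3.2.0]heptan-2-one (C3 epimers and enol forms) | O=C1C(C(C)=O)C[C@@H]2[C@H]1CC2(C)C | intermediate
6 | (1R,2R)-3,3-dimethyl-2-(3-oxobutyl)cyclobutane-1-carboxylic acid (cis epimer drawn; the trans epimer is equally usable) | OC(=O)[C@@H]1CC(C)(C)[C@@H]1CCC(C)=O | intermediate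
7 | linoleic acid, (9Z,12Z)-octadeca-9,12-dienoic acid | OC(=O)CCCCCCC/C=C\C/C=C\CCCCC | starting material
8 | pent-4-yn-1-ol | C#CCCCO | starting material
9 | pent-4-yn-1-yl (9Z,12Z)-octadeca-9,12-dienoate | C#CCCCOC(=O)CCCCCCC/C=C\C/C=C\CCCCC | intermediate
10 | 3,3-dimethyl-2-(3-oxobutyl)cyclobutyl radical with the chain-bearing carbon configured as in 6 | [CH]1CC(C)(C)[C@@H]1CCC(C)=O | intermediate
11 | 4-[(1S,2R)-3,3-dimethyl-2-(3-oxobutyl)cyclobutyl]pent-4-en-1-yl (9Z,12Z)-octadeca-9,12-dienoate (IN0146) | C=C(CCCOC(=O)CCCCCCC/C=C\C/C=C\CCCCC)[C@H]1CC(C)(C)[C@@H]1CCC(C)=O | target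

**Count**
Total steps: 5. Longest linear sequence: 4 (steps 1, 2, 3, 5).

**Steps most likely to fail**

Step 5. The risks are slow oxidative decarboxylation of an unstabilised secondary cyclobutanecarboxylate, alkyne oligomerisation at nickel, leakage to the linear alkene, incomplete trans selectivity, addition of the radical to its own ketone, and hydrogen abstraction from the bis-allylic CH2 of the linoleate. The fallback is a thermal, reductive decarboxylative cross-electrophile coupling, which is known chemistry and forms the same bond through the same radical 10 without light. It sets out from 6, 7 and 8. Acid 6 is esterified with N-hydroxyphthalimide (DIC, DMAP cat., CH2Cl2) to 1,3-dioxoisoindolin-2-yl (1R,2R)-3,3-dimethyl-2-(3-oxobutyl)cyclobutane-1-carboxylate F1. Alkynol 8 is hydrobrominated in the Markovnikov sense with Et4N·HBr2 (CH2Cl2, 40 °C) to 4-bromopent-4-en-1-ol F2, which is esterified with 7 (DIC, DMAP) to 4-bromopent-4-en-1-yl (9Z,12Z)-octadeca-9,12-dienoate F3. F1 and F3 are then coupled with NiBr2·glyme, 4,4'-di-tert-butyl-2,2'-bipyridine and Zn in DMA at rt, and the route is rejoined at 11.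

Step 1. The risks are excitation of uncomplexed cyclopentenone (racemic background reaction), weak facial shielding of the five-membered enone, formation of the head-to-head regioisomer, and hydrogen transfer in the biradical. The fallback replaces asymmetric catalysis by resolution. It sets out from 1 and 2: uncatalysed irradiation (hν > 300 nm, CH2Cl2, −40 °C) should give the racemate, that is 3 together with (1S,5S)-6,6-dimethylbicyclo[3.2.0]heptan-2-one F4. The two are separated by preparative supercritical-fluid chromatography on a chiral stationary phase, and 3 re-enters the route at step 2.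

Step 2. The risks are ketene formation from acetyl chloride and triethylamine with cycloaddition to the enamine, double acylation, and sluggish enamine formation next to the ring fusion. The fallback is aldol addition followed by oxidation. It sets out from 3: the kinetic lithium enolate (LDA, THF, −78 °C), which forms at the CH2, is added to acetaldehyde to give (1R,5R)-3-(1-hydroxyethyl)-6,6-dimethylbicyclo[3.2.0]heptan-2-one F5. Oxidation with Dess–Martin periodinane (CH2Cl2, rt) then gives 5, where the route is rejoined.

**Further compounds**
F1 | step 5 | 1,3-dioxoisoindolin-2-yl (1R,2R)-3,3-dimethyl-2-(3-oxobutyl)cyclobutane-1-carboxylate | O=C(ON1C(=O)c2ccccc2C1=O)[C@@H]3CC(C)(C)[C@@H]3CCC(C)=O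
F2 | step 5 | 4-bromopent-4-en-1-ol | C=C(Br)CCCO
F3 | step 5 | 4-bromopent-4-en-1-yl (9Z,12Z)-octadeca-9,12-dienoate | C=C(Br)CCCOC(=O)CCCCCCC/C=C\C/C=C\CCCCC
F4 | step 1 | (1S,5S)-6,6-dimethylbicyclo[3.2.0]heptan-2-one | O=C1CC[C@H]2[C@@H]1CC2(C)C
F5 | step 2 | (1R,5R)-3-(1-hydroxyethyl)-6,6-dimethylbicyclo[3.2.0]heptan-2-one | O=C1C(C(C)O)C[C@@H]2[C@H]1CC2(C)C
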